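## The problem

Labdane numbering (C1–C20) is used for every intermediate, including the monocyclic and ten-membered ones.

- Target 39 is a trans-fused decalin with five stereocentres (C2, C4, C5, C6, C10). Two are quaternary: C4 (α-CH3, β-CH2OH = C19) and C10 (β-CH3 = C20). It also carries a tetrasubstituted C8=C9 alkene and a CH2CH2 arm on C9 that ends in a β-substituted butenolide.
- Both secondary hydroxyls (2α, 6α) are equatorial. The β face of C2 and of C6 is screened by the syn-axial C19 and C20 groups, so hydride would give the axial epimers. The carbinols therefore have to come from thermodynamic (dissolving-metal) reduction of ketones, and the ring fixes them late.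
- C5 is epimerisable while C6 is a ketone. Absolute control is thus needed only at C4 and C10, and C10 must be set relative to C4. C4 alone is a weak director, because its methyl and C19 substituents differ little in size.
- The alkene is β,γ to the C6 oxygen and drifts into conjugation with a C6 ketone under acid or base. The butenolide tolerates neither hydride, dissolving metal nor strong base and must be attached last.
- The enabling feature: the oxygens at C2 and C6 are 1,5-related through C1, C10 and C5. With both as carbonyls, the C5–C10 fusion bond is the bond of a Michael addition of a C6-ketone enolate (at C5) to a C2 enone (C1=C10). Cutting it unfolds rings A and B into one ten-membered ring.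
- That ring is the product of an oxy-Cope ring expansion of a cyclohexane (C1–C6) that already holds C4. The expansion creates C8 and C9 as stereocentres, which can steer the transannular closure before they are erased in the C8=C9 alkene.

## Retrosynthesis

**C12–C13 (39 ⇒ 35 + 36).** The sp3–sp2 bond between the side-chain CH2 and the butenolide β-carbon is cut first, because the lactone would not survive the reductions that set C2 and C6. Carrying a furan instead would need an oxidation next to the electron-rich C8=C9 alkene, and building the lactone from an aldehyde costs three to four steps. A Negishi coupling of the alkylzinc from iodide 35 with 4-bromofuran-2(5H)-one 36 needs only silyl protection of three hydroxyls. Iodide 34 comes from tetraol 33 by selective substitution of the one unhindered primary alcohol.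

**C2–H, C6–H and the O-benzyl groups (33 ⇒ 32).** One dissolving-metal step is asked to give both equatorial carbinols and to remove both benzyl ethers. This is why C12–O and C19–O are carried as benzyl ethers from the start. The precursor, dione 32, has no hydroxyl stereocentre left.

**The C8=C9 alkene (32 ⇒ 30 ⇒ 28).** The alkene is reached from the conjugated 7-en-6-one 30 by deconjugation through the extended dienolate. Enone 30 comes from the saturated dione 28 by dehydrogenation. Only the C6 ketone can be dehydrogenated: C2 is flanked by CH2 groups whose β-carbons (C4, C10) are quaternary. The two ketones therefore need not be told apart, and C8 and C9 of 28 are sacrificial stereocentres.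

**C5–C10 (28 ⇒ 27), the key cut.** Breaking the fusion bond gives the (E)-cyclodec-1(10)-ene-2,6-dione 27, with C4, C8 and C9 as its only stereocentres.
- Against cuts of ring A or ring B alone, this one removes both rings and both ring-fusion stereocentres at once, and it leaves the two carbonyls exactly at the two carbinol carbons.
- An epimer mixture at C8/C9 would not serve. C8 cannot epimerise, and the "wrong" C8 epimer would close onto the other face of C10, where the C4 bias (methyl against CH2OR) is too small to resist.
- The forward reaction is therefore run on a single, matched diastereomer, in which C8-methyl and the C9 chain are both equatorial only in the desired trans-decalin.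

**C8–C9 formed, C1–C6 broken (27 ⇒ 26 ⇒ 24).** An anionic oxy-Cope rearrangement of the 1,2-dialkenylcyclohexanol 24 gives the (E)-cyclodecenone and transfers the C1/C6 configuration to C8/C9 through a chair transition state. Macrocyclisations such as ring-closing metathesis would give neither the alkene geometry nor these centres with control.
- Working the chair back shows that the alkoxide oxygen must be axial and cis to C19, with the two alkenyl groups trans-diequatorial.
- An ester at C19 would then sit 1,3-diaxial to the alkoxide and lactonise. C19 is therefore carried as CH2OBn, which also removes a late ester reduction.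
- C2 travels as a silyl ether and is oxidised after the ring expansion (26 ⇒ 27).

**C6–C7 and C2–O (24 ⇒ 20 + 21; 20 ⇒ 19 ⇒ 17).** The propenyl group is added to ketone 20 as an organocerium reagent. Equatorial attack, anti to the axial CH2OBn and trans to the C1 alkenyl group, gives exactly the relationship required above. This holds only if the C2 oxygen is trans to CH2OBn, so that the ring conformer has C1 and C2 substituents equatorial and C19 axial. C4 cannot enforce that, so a chiral copper catalyst sets C2 in the conjugate borylation of dienone 17. C1 then equilibrates trans to C2.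

**C1–C10 (17 ⇒ 10 + 14).** The sp2–sp2 bond is made by Negishi coupling of α-iodoenone 10 with the alkenylzinc from (E)-iodide 14. The iodide comes from pent-3-yn-1-ol 11 by benzylation (12) and hydrozirconation–iodination. An enone is the only ring precursor that accepts a C1 alkenyl group without β-elimination of a C2 oxygen.

**Ring A carbons and C4 (10 ⇒ 9 ⇒ 7 ⇒ 6 ⇒ 4 ⇒ 1).** Enone 9 is the Stork–Danheiser transposition product of vinylogous ester acid 6 after reduction and benzylation. Racemic 4 comes in one operation from 3,5-dimethoxybenzoic acid 1 by Birch reductive methylation and partial hydrolysis. This sets the quaternary carbon and the 1,3-dioxygenation.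
- No reliable catalytic desymmetrisation of an enolised, C2-unsubstituted 1,3-dione is available.
- The stereocentre of 4 is α to a carboxyl group, so it is resolved as an ammonium salt.
- The unwanted antipode is racemised through the achiral dione by hydrolysis and re-etherification.

## Roads not taken

**Alternative 1:** Ring B is cut at C5–C6 and C9–C10. A 1-silyloxy diene carrying the C8 methyl and the C11–C12 arm would add to the methyl-bearing double bond of a methoxy-p-quinone under a chiral cationic oxazaborolidine, giving the cis-fused enedione A1.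
- Merits: catalytic enantiocontrol, and C10, C9 and the C6 oxygen set in one convergent step. In this respect it is better than the resolution used here, and it reaches a decalin in fewer steps.
- Weak points: ring A arrives as a quinone-derived enedione. C1 carries a carbonyl that must be removed, C4 is a carbonyl that must become the quaternary CH3/CH2OH carbon with the axial hydroxymethyl group, C5 must be epimerised, and the C7=C8 alkene must be moved.
- Comparison: the chosen plan is longer up to the decalin, but the decalin it delivers already has C4 complete and oxygen only at C2 and C6.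

**Alternative 2:** C4–C5 and C10–C1 are cut on a ring B cyclohexenone. An isopropenyl copper reagent adds to C5 anti to a C6 silyloxy group, and the C10 enolate is trapped with a bromoacetate, giving the cyclohexanone A2.
- Merits: three contiguous centres from one carbinol centre, cheap reagents, and a C9 ketone that offers a direct route to the C8=C9 alkene and the side chain (enol triflate coupling). On this point it is better than the dehydrogenation–deconjugation detour used here.
- Weak points: no ring closes. Ring A still has to be built by a second carbon–carbon bond formation, and the C4 quaternary centre has to be made on an isopropenyl-derived carbon with the hydroxymethyl group axial. The alkylation of a fully substituted enolate next to the new C5 centre decides C10.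
- Comparison: the chosen plan closes both rings and has C4 in place before the key step.

**Alternative 3:** C1–C10 is cut. A 2-methylene pyran fused to ring B at C5–C6 would rearrange on heating through a boat Claisen transition state, breaking O–C6 and giving the ring A ketone A3 with a C5=C6 alkene.
- Merits: C10 is set by suprafacial chirality transfer with C4 already present. The C5=C6 alkene allows 6α-OH and 5α-H to be put in together by hydroboration, which avoids a dissolving-metal reduction at C6 and is better than the present route on that point.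
- Weak points: bond formation at a fully substituted C10 through an enforced boat, a labile exocyclic enol ether, and a precursor whose C4 and C6 centres need their own asymmetric synthesis. The C9 oxygen must still be turned into the side chain, the C8 methyl and the alkene.
- Comparison: the chosen plan forms both rings in the key step from a ring that is assembled by two robust couplings.

Key step: step 14

Assumption 1: which antipode of 1-phenylethylamine gives the less soluble salt with (R)-4 cannot be predicted; the antipode that does so is the one used.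

Assumption 2: the antipode of the Josiphos–copper catalyst that delivers boron to C2 of 17 anti to the CH2OBn group is the one used.

Step 1
Reactants: 1 3,5-dimethoxybenzoic acid
Product: 4 rac-3-methoxy-1-methyl-5-oxocyclohex-3-ene-1-carboxylic acid, via dilithium dienediolate 2 (not isolated), via 3,5-dimethoxy-1-methylcyclohexa-2,5-diene-1-carboxylic acid 3 (not isolated)
Conditions: Li, NH3(l)/THF, −78 °C; MeI; NH4Cl; then 1 M HCl, THF, 0 °C
Reagents that add atoms: iodomethane, CI; water, O
Why: Birch reductive alkylation of a benzoic acid gives the carboxylate-stabilised dianion, which is methylated at the ipso carbon (the future C4); dilute acid hydrolyses one enol ether and the product tautomerises to the vinylogous ester, which resists further hydrolysis under these conditions.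

Step 2
Reactants: 4 rac-3-methoxy-1-methyl-5-oxocyclohex-3-ene-1-carboxylic acid
Product: 6 (R)-3-methoxy-1-methyl-5-oxocyclohex-3-ene-1-carboxylic acid, via 1-phenylethylammonium salt 5 (not isolated)
Conditions: 1-phenylethylamine (0.55 equiv, enantiomer giving the less soluble salt with the (R)-acid), EtOAc/EtOH, recrystallise; salt partitioned between MTBE and cold 1 M KHSO4
Reagents that add atoms: none
Why: Classical resolution through diastereomeric ammonium carboxylates; the stereocentre is the carbon α to the carboxylate, so the salts should differ well, and the unwanted antipode is returned to racemic 4 through the achiral 1,3-dione (aqueous acid, then MeOH/H+).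

Step 3
Reactants: 6 (R)-3-methoxy-1-methyl-5-oxocyclohex-3-ene-1-carboxylic acid
Product: 7 (5S)-5-(hydroxymethyl)-3-methoxy-5-methylcyclohex-2-en-1-ol (both C1 epimers)
Conditions: LiAlH4, THF, 0 °C → reflux; H2O, 15% NaOH work-up
Reagents that add atoms: none
Why: LiAlH4 reduces the carboxylate to the primary alcohol and the vinylogous ester carbonyl by 1,2-addition (first half of a Stork–Danheiser transposition); the basic work-up keeps the enol ether, and the new carbinol centre is lost in step 4.

Step 4
Reactants: 7 (5S)-5-(hydroxymethyl)-3-methoxy-5-methylcyclohex-2-en-1-ol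
Product: 9 (S)-5-[(benzyloxy)methyl]-5-methylcyclohex-2-en-1-one, via bis(benzyl ether) 8 (not isolated)
Conditions: NaH, BnBr, n-Bu4NI (cat.), THF/DMF, 0 °C → rt; then 1 M HCl, THF, rt
Reagents that add atoms: benzyl bromide, BrCc1ccccc1; water, O
Why: Williamson etherification of both alkoxides, then acid ionises the vinylogous acetal (loss of benzyl alcohol) and completes the Stork–Danheiser enone transposition; benzylating before the enone appears prevents intramolecular oxa-Michael addition of the C19 hydroxyl.

Step 5
Reactants: 9 (S)-5-[(benzyloxy)methyl]-5-methylcyclohex-2-en-1-one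
Product: 10 (S)-5-[(benzyloxy)methyl]-2-iodo-5-methylcyclohex-2-en-1-one
Conditions: I2, pyridine/CH2Cl2 (1:1), 0 °C → rt
Reagents that add atoms: iodine, II
Why: α-Iodination of a cyclic enone by conjugate addition of pyridine, iodination of the enolate and elimination; the β-carbon (C2) keeps its hydrogen.

Step 6
Reactants: 11 pent-3-yn-1-ol
Product: 12 benzyl pent-3-yn-1-yl ether
Conditions: NaH, BnBr, n-Bu4NI (cat.), THF, 0 °C → rt
Reagents that add atoms: benzyl bromide, BrCc1ccccc1
Why: Williamson ether synthesis on a primary alcohol.

Step 7
Reactants: 12 benzyl pent-3-yn-1-yl ether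
Product: 14 (E)-{[(4-iodopent-3-en-1-yl)oxy]methyl}benzene, via alkenylzirconocene chloride 13 (not isolated)
Conditions: Cp2Zr(H)Cl (1.5 equiv), THF, rt → 40 °C; I2, 0 °C
Reagents that add atoms: iodine, II
Why: syn-Hydrozirconation of the internal alkyne; with excess Cp2Zr(H)Cl the regioisomers equilibrate to zirconium on the less hindered, methyl-bearing carbon (C10), and iodinolysis with retention gives the (E)-iodide, the minor regioisomer being removed by chromatography.

Step 8
Reactants: 14 (E)-{[(4-iodopent-3-en-1-yl)oxy]methyl}benzene; 10 (S)-5-[(benzyloxy)methyl]-2-iodo-5-methylcyclohex-2-en-1-one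
Product: 17 (S)-5-[(benzyloxy)methyl]-2-[(E)-5-(benzyloxy)pent-2-en-2-yl]-5-methylcyclohex-2-en-1-one, via alkenyllithium 15 (not isolated), via alkenylzinc chloride 16 (not isolated)
Conditions: 14, t-BuLi (2.1 equiv), Et2O, −78 °C; ZnCl2, THF, −78 → 0 °C; then 10, Pd(PPh3)4 (5 mol %), THF, rt
Reagents that add atoms: none
Why: Negishi coupling of an α-iodoenone with an alkenylzinc reagent forms C1–C10; iodine–lithium exchange, transmetalation and coupling all retain the alkene geometry.

Step 9
Reactants: 17 (S)-5-[(benzyloxy)methyl]-2-[(E)-5-(benzyloxy)pent-2-en-2-yl]-5-methylcyclohex-2-en-1-one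
Product: 19 (2R,3S,5S)-5-[(benzyloxy)methyl]-2-[(E)-5-(benzyloxy)pent-2-en-2-yl]-3-hydroxy-5-methylcyclohexan-1-one, via β-boryl ketone 18 (not isolated)
Conditions: CuCl (5 mol %), NaOt-Bu (10 mol %), Josiphos (6 mol %) of the handedness that delivers the (2R,3S,5S) product, B2pin2, MeOH, THF, 0 °C → rt; then NaBO3·4H2O, THF/H2O, 0 °C
Reagents that add atoms: sodium perborate tetrahydrate, [Na+].[O-]B1OO1.O.O.O.O
Why: Copper-catalysed conjugate borylation of the enone with a chiral bisphosphine, so that the catalyst and not the nearly unbiased C4 centre chooses the face at C2 (anti to CH2OBn); the enolate is protonated by methanol and C1 equilibrates to the 1,2-trans diequatorial isomer, and perborate oxidises the C–B bond with retention.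

Step 10
Reactants: 19 (2R,3S,5S)-5-[(benzyloxy)methyl]-2-[(E)-5-(benzyloxy)pent-2-en-2-yl]-3-hydroxy-5-methylcyclohexan-1-one
Product: 20 (2R,3S,5S)-5-[(benzyloxy)methyl]-2-[(E)-5-(benzyloxy)pent-2-en-2-yl]-5-methyl-3-[(triethylsilyl)oxy]cyclohexan-1-one
Conditions: TESCl, imidazole, CH2Cl2, 0 °C
Reagents that add atoms: chlorotriethylsilane, CC[Si](Cl)(CC)CC
Why: Silylation of the secondary alcohol under mild base, which blocks retro-aldol cleavage and β-elimination in the next two steps.

Step 11
Reactants: 21 (E)-1-bromoprop-1-ene; 20 (2R,3S,5S)-5-[(benzyloxy)methyl]-2-[(E)-5-(benzyloxy)pent-2-en-2-yl]-5-methyl-3-[(triethylsilyl)oxy]cyclohexan-1-one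
Product: 24 (1R,2R,3S,5S)-5-[(benzyloxy)methyl]-2-[(E)-5-(benzyloxy)pent-2-en-2-yl]-5-methyl-1-[(E)-prop-1-en-1-yl]-3-[(triethylsilyl)oxy]cyclohexan-1-ol, via (E)-propenyllithium 22 (not isolated), via (E)-propenylcerium dichloride 23 (not isolated)
Conditions: 21, t-BuLi (2 equiv), Et2O/THF, −78 °C; anhydrous CeCl3, THF, −78 °C; then 20, −78 °C
Reagents that add atoms: none
Why: Organocerium 1,2-addition, which suppresses enolisation of the acidic allylic α-hydrogen; in the chair with the C1 and C2 substituents equatorial and CH2OBn axial the reagent attacks equatorially, anti to the axial CH2OBn and trans to the C1 alkenyl group, giving the axial C6 carbinol cis to C19 with trans-diequatorial alkenyl groups.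

Step 12
Reactants: 24 (1R,2R,3S,5S)-5-[(benzyloxy)methyl]-2-[(E)-5-(benzyloxy)pent-2-en-2-yl]-5-methyl-1-[(E)-prop-1-en-1-yl]-3-[(triethylsilyl)oxy]cyclohexan-1-ol
Product: 26 (3R,4S,5E,7S,9S)-9-[(benzyloxy)methyl]-4-[2-(benzyloxy)ethyl]-7-hydroxy-3,5,9-trimethylcyclodec-5-en-1-one, via triethylsilyl ether 25 (not isolated)
Conditions: KH, 18-crown-6, THF, 0 °C → rt; MeOH, −78 °C; then HF·pyridine, pyridine, THF, 0 °C
Reagents that add atoms: none
Why: Anionic oxy-Cope rearrangement through the chair transition state open to the trans-diequatorial dialkenyl alkoxide breaks C1–C6 and forms C8–C9, giving the (E)-C1=C10 alkene; the C8 methyl and the C9 chain are both pseudo-equatorial in that chair, so C1/C6 chirality is transferred to (8R,9S), and buffered fluoride then removes the silyl group without acid that could trigger transannular reactions.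

Step 13
Reactants: 26 (3R,4S,5E,7S,9S)-9-[(benzyloxy)methyl]-4-[2-(benzyloxy)ethyl]-7-hydroxy-3,5,9-trimethylcyclodec-5-en-1-one
Product: 27 (3R,6E,8S,9R)-3-[(benzyloxy)methyl]-8-[2-(benzyloxy)ethyl]-3,7,9-trimethylcyclodec-6-ene-1,5-dione (labdane numbering: C2 and C6 ketones, (E)-C1=C10, 4R,8R,9S)
Conditions: Dess–Martin periodinane, pyridine, CH2Cl2, 0 °C → rt
Reagents that add atoms: none
Why: Buffered Dess–Martin oxidation of the allylic C2 alcohol gives the enone without acid or base strong enough to start the transannular chemistry.

Step 14
Reactants: 27 (3R,6E,8S,9R)-3-[(benzyloxy)methyl]-8-[2-(benzyloxy)ethyl]-3,7,9-trimethylcyclodec-6-ene-1,5-dione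
Product: 28 12,19-bis(benzyloxy)-13,14,15,16-tetranorlabdane-2,6-dione (5α-H, 8α-methyl, 9β-chain, 10β-methyl; trans-fused)
Conditions: K2CO3 (0.3 equiv), MeOH/THF (1:1), 0 °C → rt
Reagents that add atoms: none
Why: Carbonate in methanol enolises the C6 ketone reversibly on both sides, but only the C5 enolate can reach C10, the β-carbon of the (E)-C2 enone, across the ring; it adds there and the resulting C2 enolate is protonated to the 1,5-diketone 28. The closest known reaction type is the transannular Michael addition of macrocyclic keto-enones that fold into trans-decalins, an intramolecular ketone-enolate addition to a β,β-disubstituted enone driven by loss of medium-ring strain. The one new bond closes ring B (C5–C10) in a 6-(enolendo)-exo-trig mode and ring A (C10, C1–C5) in a 6-(enolexo)-endo-trig mode; closures from the C7 or C3 enolates would need four-membered rings and are not viable. C10 is controlled by the C8 and C9 centres set in step 12: in the chair–chair transition state leading to 28 the C8 methyl and the C9 chain are both equatorial, whereas attack on the other face of C10 would make both axial and put the C8 and C18 methyl groups syn-axial to C20. C5 is set as the trans fusion by the same folding and, being α to the C6 ketone, is corrected by epimerisation should any cis isomer form. The selectivity needed is thus the facial one at C10 relative to C4, and the matched C8/C9 pair secures it, helped by the reversibility of the addition, which lets the most stable trans-dione accumulate. Exchange of the C9 hydrogen (γ to the enone) under the conditions does no harm, because the all-equatorial product remains the sink.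

Step 15
Reactants: 28 12,19-bis(benzyloxy)-13,14,15,16-tetranorlabdane-2,6-dione
Product: 30 12,19-bis(benzyloxy)-13,14,15,16-tetranorlabd-7-ene-2,6-dione, via bis(trimethylsilyl enol ether) 29 (not isolated)
Conditions: LiHMDS (2.5 equiv), TMSCl, THF, −78 °C; then Pd(OAc)2 (1.2 equiv), MeCN, rt
Reagents that add atoms: none
Why: Saegusa–Ito dehydrogenation: kinetic enol silane formation at C6 goes toward C7 (C5 is a methine between two quaternary carbons) and the palladium enolate loses the C8 hydrogen; the C2 enol silane has no β-hydrogen on either side (C4 and C10 are quaternary) and returns to the ketone on work-up.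

Step 16
Reactants: 30 12,19-bis(benzyloxy)-13,14,15,16-tetranorlabd-7-ene-2,6-dione
Product: 32 12,19-bis(benzyloxy)-13,14,15,16-tetranorlabd-8-ene-2,6-dione, via potassium dienolate 31 (not isolated)
Conditions: KOt-Bu (3 equiv), t-BuOH/THF, rt; inverse quench into 10% aq. AcOH, 0 °C
Reagents that add atoms: none
Why: Deconjugation of an enone through its extended dienolate and kinetic protonation at the α-carbon (C7); the thermodynamic dienolate is the endocyclic one (axial 9α-H aligned with the enone π system), which gives the tetrasubstituted C8=C9 alkene and erases C8 and C9 as stereocentres.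

Step 17
Reactants: 32 12,19-bis(benzyloxy)-13,14,15,16-tetranorlabd-8-ene-2,6-dione
Product: 33 13,14,15,16-tetranorlabd-8-ene-2α,6α,12,19-tetraol
Conditions: Li, NH3(l)/THF, t-BuOH, −78 → −33 °C (dione added to the metal solution); solid NH4Cl
Reagents that add atoms: none
Why: Dissolving-metal reduction of hindered cyclohexanones gives the thermodynamically favoured equatorial alcohols (2α and 6α), where hydrides would attack the open α face and give the axial epimers; the same electrons cleave both benzyl ethers and leave the isolated tetrasubstituted alkene untouched.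

Step 18
Reactants: 33 13,14,15,16-tetranorlabd-8-ene-2α,6α,12,19-tetraol
Product: 34 12-iodo-13,14,15,16-tetranorlabd-8-ene-2α,6α,19-triol
Conditions: I2 (1.15 equiv), PPh3 (1.2 equiv), imidazole, THF/MeCN, −20 → 0 °C
Reagents that add atoms: iodine, II
Why: Appel-type iodination; only the unhindered primary C12 alkoxyphosphonium ion is displaced by iodide at low temperature, the neopentyl axial C19 and the secondary hydroxyls being too hindered.

Step 19
Reactants: 34 12-iodo-13,14,15,16-tetranorlabd-8-ene-2α,6α,19-triol
Product: 35 12-iodo-2α,6α,19-tris[(trimethylsilyl)oxy]-13,14,15,16-tetranorlabd-8-ene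
Conditions: TMSOTf (3.6 equiv), 2,6-lutidine, CH2Cl2, −78 → 0 °C
Reagents that add atoms: trimethylsilyl trifluoromethanesulfonate, C[Si](C)(C)OS(=O)(=O)C(F)(F)F
Why: Exhaustive silylation with a silyl triflate and a non-nucleophilic base masks the three hydroxyls for the organozinc step without touching the primary iodide.

Step 20
Reactants: 35 12-iodo-2α,6α,19-tris[(trimethylsilyl)oxy]-13,14,15,16-tetranorlabd-8-ene; 36 4-bromofuran-2(5H)-one
Product: 39 2α,6α,19-trihydroxylabda-8,13-dien-15,16-olide, via alkylzinc iodide 37 (not isolated), via tris(trimethylsilyl) ether 38 (not isolated)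
Conditions: Zn dust (activated), LiCl, THF, 40 °C; then 36, Pd(OAc)2 (3 mol %), SPhos (6 mol %), THF, rt; then 1 M HCl, MeOH, 0 °C → rt
Reagents that add atoms: none
Why: Zinc insertion into the primary iodide and Negishi sp3–sp2 coupling with the β-bromobutenolide form C12–C13 under neutral conditions that the lactone tolerates; dilute acid then removes the three trimethylsilyl ethers.

## Compound list

1 | 3,5-dimethoxybenzoic acid | COc1cc(OC)cc(C(=O)O)c1 | starting material
2 | dilithium dienediolate from Birch reduction of 1 | COC1=CC(=C([O-])[O-])C=C(OC)C1.[Li+].[Li+] | intermediate (not isolated)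
3 | 3,5-dimethoxy-1-methylcyclohexa-2,5-diene-1-carboxylic acid | COC1=CC(C)(C(=O)O)C=C(OC)C1 | intermediate (not isolated)
4 | rac-3-methoxy-1-methyl-5-oxocyclohex-3-ene-1-carboxylic acid | O=C1C=C(OC)CC(C)(C(=O)O)C1 | intermediate
5 | 1-phenylethylammonium (R)-3-methoxy-1-methyl-5-oxocyclohex-3-ene-1-carboxylate (the structure does not show the hand of the amine) | O=C1C=C(OC)C[C@@](C)(C(=O)[O-])C1.CC([NH3+])c1ccccc1 | intermediate (not isolated)
6 | (R)-3-methoxy-1-methyl-5-oxocyclohex-3-ene-1-carboxylic acid | O=C1C=C(OC)C[C@@](C)(C(=O)O)C1 | intermediate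
7 | (5S)-5-(hydroxymethyl)-3-methoxy-5-methylcyclohex-2-en-1-ol (both C1 epimers) | OC1C=C(OC)C[C@@](C)(CO)C1 | intermediate
8 | bis(benzyl ether) of 7 | C1(OCc2ccccc2)C=C(OC)C[C@@](C)(COCc3ccccc3)C1 | intermediate (not isolated)
9 | (S)-5-[(benzyloxy)methyl]-5-methylcyclohex-2-en-1-one | O=C1C[C@@](C)(COCc2ccccc2)CC=C1 | intermediate
10 | (S)-5-[(benzyloxy)methyl]-2-iodo-5-methylcyclohex-2-en-1-one | O=C1C[C@@](C)(COCc2ccccc2)CC=C1I | intermediate
11 | pent-3-yn-1-ol | CC#CCCO | starting material
12 | benzyl pent-3-yn-1-yl ether | CC#CCCOCc1ccccc1 | intermediate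
13 | [(E)-5-(benzyloxy)pent-2-en-2-yl]chlorobis(cyclopentadienyl)zirconium | C/C(=C\CCOCc1ccccc1)[Zr](Cl)(C2C=CC=C2)C3C=CC=C3 | intermediate (not isolated)
14 | (E)-{[(4-iodopent-3-en-1-yl)oxy]methyl}benzene | C/C(I)=C\CCOCc1ccccc1 | intermediate
15 | [5-(benzyloxy)pent-2-en-2-yl]lithium (lithium trans to the chain, as iodine in 14) | C/C([Li])=C\CCOCc1ccccc1 | intermediate (not isolated)
16 | [(E)-5-(benzyloxy)pent-2-en-2-yl]zinc chloride | C/C([Zn]Cl)=C\CCOCc1ccccc1 | intermediate (not isolated)
17 | (S)-5-[(benzyloxy)methyl]-2-[(E)-5-(benzyloxy)pent-2-en-2-yl]-5-methylcyclohex-2-en-1-one | O=C1C[C@@](C)(COCc2ccccc2)CC=C1/C(C)=C/CCOCc3ccccc3 | intermediate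
18 | 3-(pinacolboryl) ketone from 17 (boron trans to CH2OBn, alkenyl trans to boron) | O=C1C[C@@](C)(COCc2ccccc2)C[C@H](B3OC(C)(C)C(C)(C)O3)[C@H]1/C(C)=C/CCOCc4ccccc4 | intermediate (not isolated)
19 | (2R,3S,5S)-5-[(benzyloxy)methyl]-2-[(E)-5-(benzyloxy)pent-2-en-2-yl]-3-hydroxy-5-methylcyclohexan-1-one (OH trans to CH2OBn and to the alkenyl group) | O=C1C[C@@](C)(COCc2ccccc2)C[C@H](O)[C@H]1/C(C)=C/CCOCc3ccccc3 | intermediate
20 | (2R,3S,5S)-5-[(benzyloxy)methyl]-2-[(E)-5-(benzyloxy)pent-2-en-2-yl]-5-methyl-3-[(triethylsilyl)oxy]cyclohexan-1-one | O=C1C[C@@](C)(COCc2ccccc2)C[C@H](O[Si](CC)(CC)CC)[C@H]1/C(C)=C/CCOCc3ccccc3 | intermediate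
21 | (E)-1-bromoprop-1-ene | C/C=C/Br | starting material
22 | (E)-prop-1-en-1-yllithium | C/C=C/[Li] | intermediate (not isolated)
23 | (E)-prop-1-en-1-ylcerium dichloride | C/C=C/[Ce](Cl)Cl | intermediate (not isolated)
24 | (1R,2R,3S,5S)-5-[(benzyloxy)methyl]-2-[(E)-5-(benzyloxy)pent-2-en-2-yl]-5-methyl-1-[(E)-prop-1-en-1-yl]-3-[(triethylsilyl)oxy]cyclohexan-1-ol (OH cis to CH2OBn; alkenyl groups trans) | O[C@@]1(/C=C/C)C[C@@](C)(COCc2ccccc2)C[C@H](O[Si](CC)(CC)CC)[C@H]1/C(C)=C/CCOCc3ccccc3 | intermediate
25 | triethylsilyl ether of 26 | O=C1C[C@@H](C)[C@H](CCOCc2ccccc2)/C(C)=C/[C@@H](O[Si](CC)(CC)CC)C[C@](C)(COCc3ccccc3)C1 | intermediate (not isolated)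
26 | (3R,4S,5E,7S,9S)-9-[(benzyloxy)methyl]-4-[2-(benzyloxy)ethyl]-7-hydroxy-3,5,9-trimethylcyclodec-5-en-1-one | O=C1C[C@@H](C)[C@H](CCOCc2ccccc2)/C(C)=C/[C@@H](O)C[C@](C)(COCc3ccccc3)C1 | intermediate
27 | (3R,6E,8S,9R)-3-[(benzyloxy)methyl]-8-[2-(benzyloxy)ethyl]-3,7,9-trimethylcyclodec-6-ene-1,5-dione | O=C1C[C@@H](C)[C@H](CCOCc2ccccc2)/C(C)=C/C(=O)C[C@](C)(COCc3ccccc3)C1 | intermediate (key-step precursor)
28 | 12,19-bis(benzyloxy)-13,14,15,16-tetranorlabdane-2,6-dione (5α-H, 8α-CH3, 9β-chain, 10β-CH3) | C[C@H]1[C@H](CCOCc2ccccc2)[C@@]3(C)CC(=O)C[C@](C)(COCc4ccccc4)[C@@H]3C(=O)C1 | intermediate (key-step product)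
29 | 2,6-bis[(trimethylsilyl)oxy]-1,6-diene from 28 (C2 enol ether as the 1-ene or 2-ene regioisomer) | C[C@H]1[C@H](CCOCc2ccccc2)[C@@]3(C)C=C(O[Si](C)(C)C)C[C@](C)(COCc4ccccc4)[C@@H]3C(O[Si](C)(C)C)=C1 | intermediate (not isolated)
30 | 12,19-bis(benzyloxy)-13,14,15,16-tetranorlabd-7-ene-2,6-dione (5α-H, 9β-chain) | CC=1[C@H](CCOCc2ccccc2)[C@@]3(C)CC(=O)C[C@](C)(COCc4ccccc4)[C@@H]3C(=O)C=1 | intermediate
31 | potassium 6,8-dienolate of 30 | CC1=C(CCOCc2ccccc2)[C@@]3(C)CC(=O)C[C@](C)(COCc4ccccc4)[C@@H]3C([O-])=C1.[K+] | intermediate (not isolated)
32 | 12,19-bis(benzyloxy)-13,14,15,16-tetranorlabd-8-ene-2,6-dione | CC1=C(CCOCc2ccccc2)[C@@]3(C)CC(=O)C[C@](C)(COCc4ccccc4)[C@@H]3C(=O)C1 | intermediate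
33 | 13,14,15,16-tetranorlabd-8-ene-2α,6α,12,19-tetraol | CC1=C(CCO)[C@@]2(C)C[C@@H](O)C[C@](C)(CO)[C@@H]2[C@@H](O)C1 | intermediate
34 | 12-iodo-13,14,15,16-tetranorlabd-8-ene-2α,6α,19-triol | CC1=C(CCI)[C@@]2(C)C[C@@H](O)C[C@](C)(CO)[C@@H]2[C@@H](O)C1 | intermediate
35 | 12-iodo-2α,6α,19-tris[(trimethylsilyl)oxy]-13,14,15,16-tetranorlabd-8-ene | CC1=C(CCI)[C@@]2(C)C[C@@H](O[Si](C)(C)C)C[C@](C)(CO[Si](C)(C)C)[C@@H]2[C@@H](O[Si](C)(C)C)C1 | intermediate
36 | 4-bromofuran-2(5H)-one | O=C1C=C(Br)CO1 | starting material
37 | alkylzinc iodide from 35 | CC1=C(CC[Zn]I)[C@@]2(C)C[C@@H](O[Si](C)(C)C)C[C@](C)(CO[Si](C)(C)C)[C@@H]2[C@@H](O[Si](C)(C)C)C1 | intermediate (not isolated)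
38 | 2α,6α,19-tris[(trimethylsilyl)oxy]labda-8,13-dien-15,16-olide | CC1=C(CCC2=CC(=O)OC2)[C@@]3(C)C[C@@H](O[Si](C)(C)C)C[C@](C)(CO[Si](C)(C)C)[C@@H]3[C@@H](O[Si](C)(C)C)C1 | intermediate (not isolated)
39 | 2α,6α,19-trihydroxylabda-8,13-dien-15,16-olide (2R,4S,5R,6S,10S) | CC1=C(CCC2=CC(=O)OC2)[C@@]2(C)C[C@@H](O)C[C@](C)(CO)[C@@H]2[C@@H](O)C1 | target

## Step count and least certain steps

Total: 20 steps. Longest linear sequence: 18 steps from 1 (steps 1–5 and 8–20). The side-chain branch (steps 6 and 7) joins at step 8.

**Step 14 (key step).** The most likely failure is that base moves the C1=C10 double bond out of conjugation (deprotonation at C9) or that reversible transannular aldol addition of the C7 enolate to the C2 carbonyl outruns C5–C10 bond formation at a doubly neopentyl site.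
- Fallback: leave the enolate manifold for enamine catalysis. Setting out from 27, pyrrolidine and acetic acid (substoichiometric, DMSO, rt) form the C6 enamines reversibly.
- Only the 5,6-enamine of 27, the pyrrolidine enamine F1, can add to C10. It gives the 6-pyrrolidinyl-6-ene of the decalin, the enamine F2.
- Aqueous work-up hydrolyses F2, and the route is rejoined at 28.

**Step 9.** The copper-boryl addition to the α-branched, cross-conjugated enone may be slow or poorly face-selective, and the β-hydroxy ketone may dehydrate during oxidation.
- Fallback: give up catalyst control and rely on separation and recycling. Setting out from 17, an achiral catalyst (CuCl, NaOt-Bu, dppf, B2pin2, MeOH, then NaBO3) gives 19 together with its C2,C1-epimer.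
- The epimer, (2S,3R,5S)-hydroxy ketone F3, is separated by chromatography and returned to 17 by dehydration (DBU, toluene, 60 °C).
- The sequence rejoins the route at 19.

**Step 12.** The potassium alkoxide may suffer 1,3-migration of the silyl group to the tertiary oxygen, or a boat pathway may erode the alkene geometry and the C8/C9 transfer.
- Fallback: neutral, thermal siloxy-Cope rearrangement. Setting out from 24, TMSOTf and 2,6-lutidine give the tertiary trimethylsilyl ether F4.
- Heating F4 (decalin, 220 °C, sealed tube) gives the ring-expanded trimethylsilyl enol ether F5 through the same chair.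
- HF·pyridine cleaves both silyl groups, and the route is rejoined at 26.

**Step 16.** Deprotonation at the C17 methyl (exocyclic alkene) or reconjugation during the quench may compete.
- Fallback: pass through a neutral dienol silyl ether. Setting out from 30, TBSOTf and Et3N under equilibrating conditions give the 2,6-bis(silyloxy)-1,6,8-triene, the bis(tert-butyldimethylsilyl) dienol ether F6.
- Fluoride with acetic acid at −78 °C protonates F6 at C7 and C1, and the route is rejoined at 32.

**Step 20.** Zinc insertion may stall, or the alkylzinc may be lost by protonation or β-hydride elimination before it couples with the base-sensitive bromobutenolide.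
- Fallback: bring C13–C16 in as a furan and oxidise it. Setting out from 35 (through 37), palladium-catalysed Negishi coupling with 3-bromofuran gives the tris(trimethylsilyl) furan F7.
- Dilute acid gives the furan triol F8.
- Photooxygenation in the presence of i-Pr2NEt (rose bengal, −78 °C) gives the 16-hydroxybutenolide F9. Reduction with NaBH4 and acidification returns the route at 39.
- The risk there is competing ene reaction of singlet oxygen at C8=C9.

## Further compounds

F1 | step 14 | 6-(pyrrolidin-1-yl)-5,6-ene (C6 enamine) of 27 | C1(N2CCCC2)=C[C@@](C)(COCc3ccccc3)CC(=O)/C=C(C)/[C@@H](CCOCc4ccccc4)[C@H](C)C1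
F2 | step 14 | 6-(pyrrolidin-1-yl)-6-ene (C6 enamine) of 28 | C[C@H]1[C@H](CCOCc2ccccc2)[C@@]3(C)CC(=O)C[C@](C)(COCc4ccccc4)[C@@H]3C(N5CCCC5)=C1
F3 | step 9 | (2S,3R,5S)-5-[(benzyloxy)methyl]-2-[(E)-5-(benzyloxy)pent-2-en-2-yl]-3-hydroxy-5-methylcyclohexan-1-one | O=C1C[C@@](C)(COCc2ccccc2)C[C@@H](O)[C@@H]1/C(C)=C/CCOCc3ccccc3
F4 | step 12 | trimethylsilyl ether of 24 | C[Si](C)(C)O[C@@]1(/C=C/C)C[C@@](C)(COCc2ccccc2)C[C@H](O[Si](CC)(CC)CC)[C@H]1/C(C)=C/CCOCc3ccccc3
F5 | step 12 | C6 trimethylsilyl enol ether of 25 | C[Si](C)(C)OC1=C[C@@H](C)[C@H](CCOCc2ccccc2)/C(C)=C/[C@@H](O[Si](CC)(CC)CC)C[C@](C)(COCc3ccccc3)C1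
F6 | step 16 | 2,6-bis[(tert-butyldimethylsilyl)oxy]-1,6,8-triene from 30 | CC1=C(CCOCc2ccccc2)[C@@]3(C)C=C(O[Si](C)(C)C(C)(C)C)C[C@](C)(COCc4ccccc4)[C@@H]3C(O[Si](C)(C)C(C)(C)C)=C1
F7 | step 20 | 15,16-epoxy-2α,6α,19-tris[(trimethylsilyl)oxy]labda-8,13(16),14-triene | CC1=C(CCc2ccoc2)[C@@]3(C)C[C@@H](O[Si](C)(C)C)C[C@](C)(CO[Si](C)(C)C)[C@@H]3[C@@H](O[Si](C)(C)C)C1
F8 | step 20 | 15,16-epoxylabda-8,13(16),14-triene-2α,6α,19-triol | CC1=C(CCc2ccoc2)[C@@]3(C)C[C@@H](O)C[C@](C)(CO)[C@@H]3[C@@H](O)C1
F9 | step 20 | 2α,6α,16,19-tetrahydroxylabda-8,13-dien-15,16-olide (C16 epimers) | CC1=C(CCC2=CC(=O)OC2O)[C@@]3(C)C[C@@H](O)C[C@](C)(CO)[C@@H]3[C@@H](O)C1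
A1 | alternative 1 | cis-fused Diels–Alder enedione adduct | COC1=CC(=O)[C@H]2[C@@H](O[Si](C)(C)C(C)(C)C)C=C(C)[C@@H](CCOC(=O)C(C)(C)C)[C@@]2(C)C1=O
A2 | alternative 2 | 2,2,3,4-tetrasubstituted cyclohexanone from conjugate addition–alkylation | O=C1[C@@](C)(CC(=O)OCC)[C@H](C(C)=C)[C@@H](O[Si](C)(C)C(C)(C)C)CC1
A3 | alternative 3 | 2-oxo decalin with C5=C6 alkene from the Claisen rearrangement | O=C1C[C@](C)(CO[Si](C)(C)C(C)(C)C)C2=CCCC(OCc3ccc(OC)cc3)[C@@]2(C)C1
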